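## Retrosynthetic overview

1. The last C–O events are the C2′ hydroxyl (catalytic enantioselective α-hydroxylation of the C8 2-methylacetoacetate 27) and the C8 ester (acylation of the 8-hydroxy germacranolide 24).
2. Ring order: the ten-membered carbocycle closes first (C6–C7, intramolecular allylchromium addition of a 2-(bromomethyl)enoate to the C6 enal); the γ-lactone (C6–O–C12) closes second, in the same pot.
3. Key disconnection C9–O: the isobutyrate is installed and C9 is set by a stereoconvergent phosphine-catalysed allylic acyloxylation of a Morita–Baylis–Hillman (MBH)-type carbonate; C8/C9 then steer C6/C7 in the ring closure.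
4. The carbonate comes from a Nozaki–Hiyama–Kishi union (C9–C10) of bromoenoate 7 (from nerol: C1–C6, C10, C14, C15) with aldehyde 11 (from methyl (S)-glycerate acetonide: C7–C9); C11–C13 come from methyl propiolate.

Assumption: positions are numbered as in germacranolides (ring C1–C10, lactone carbons C11–C13, ester carbon C14, methyl C15, acyl carbons primed), and 8 and 25 are bought.

## Route

Step 1
Reactants: 1 nerol
Product: 2 neryl triethylsilyl ether
Conditions: Et3SiCl, imidazole, CH2Cl2, 0 °C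
Reagents that add atoms: chlorotriethylsilane, CC[Si](Cl)(CC)CC
Why: Standard silylation of the primary allylic alcohol; the (Z)-alkene is untouched.

Step 2
Reactants: 2 neryl triethylsilyl ether
Product: 4 (4Z)-4-methyl-6-(triethylsilyloxy)hex-4-enal, via ozonide 3 (not isolated)
Conditions: O3 (1.0 equiv, Sudan red 7B end-point), CH2Cl2, −78 °C; then Me2S, −78 °C to rt
Reagents that add atoms: ozone, [O-][O+]=O
Why: Chemoselective ozonolysis of the remote, more electron-rich trisubstituted alkene (the 2,3-alkene is deactivated by the allylic oxygen), followed by reductive work-up.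

Step 3
Reactants: 4 (4Z)-4-methyl-6-(triethylsilyloxy)hex-4-enal; 5 methyl (triphenylphosphoranylidene)acetate
Product: 7 methyl (2Z,6Z)-2-bromo-6-methyl-8-(triethylsilyloxy)octa-2,6-dienoate, via bromo ylide 6 (not isolated)
Conditions: 5, N-bromosuccinimide, CH2Cl2, −20 °C; then 4, rt
Reagents that add atoms: N-bromosuccinimide, O=C1CCC(=O)N1Br
Why: One-pot ylide bromination and Wittig olefination; the stabilised α-bromo ylide gives the (Z)-2-bromoenoate (bromine cis to the chain), which is the geometry needed for C1=C10.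

Step 4
Reactants: 8 methyl (4S)-2,2-dimethyl-1,3-dioxolane-4-carboxylate
Product: 9 methyl (2S)-2,3-dihydroxypropanoate
Conditions: p-TsOH (cat.), MeOH, rt
Reagents that add atoms: none
Why: Acid-catalysed transacetalisation frees the diol without touching the stereocentre that becomes C8.

Step 5
Reactants: 9 methyl (2S)-2,3-dihydroxypropanoate
Product: 10 methyl (2S)-2,3-bis(triethylsilyloxy)propanoate
Conditions: Et3SiCl (2.2 equiv), imidazole, DMF, 0 °C
Reagents that add atoms: chlorotriethylsilane, CC[Si](Cl)(CC)CC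
Why: Bis-silylation; the primary silyl ether is later oxidised directly and the secondary one protects O8 as a non-leaving ether.

Step 6
Reactants: 10 methyl (2S)-2,3-bis(triethylsilyloxy)propanoate
Product: 11 (2S)-2,3-bis(triethylsilyloxy)propanal
Conditions: iBu2AlH (1.05 equiv), CH2Cl2, −78 °C; Rochelle salt work-up
Reagents that add atoms: none
Why: Partial reduction of an α-alkoxy ester stops at the aldehyde through the chelated aluminium hemiacetal.

Step 7
Reactants: 7 methyl (2Z,6Z)-2-bromo-6-methyl-8-(triethylsilyloxy)octa-2,6-dienoate; 11 (2S)-2,3-bis(triethylsilyloxy)propanal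
Product: 12 methyl (2E,6Z)-2-[(2S)-1-hydroxy-2,3-bis(triethylsilyloxy)propyl]-6-methyl-8-(triethylsilyloxy)octa-2,6-dienoate (both C9 epimers)
Conditions: CrCl2 (4 equiv), NiCl2 (2 mol %), DMF, rt
Reagents that add atoms: none
Why: Nozaki–Hiyama–Kishi vinylation forms C9–C10 with retention of alkene geometry; C9 forms as an epimer mixture (Felkin–Anh product major), which is harmless because step 9 is stereoconvergent.

Step 8
Reactants: 12 allylic alcohol (both C9 epimers)
Product: 13 methyl (2E,6Z)-2-[(2S)-1-(tert-butoxycarbonyloxy)-2,3-bis(triethylsilyloxy)propyl]-6-methyl-8-(triethylsilyloxy)octa-2,6-dienoate (both C9 epimers)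
Conditions: Boc2O, DMAP (cat.), CH2Cl2, rt
Reagents that add atoms: di-tert-butyl dicarbonate, CC(C)(C)OC(=O)OC(=O)OC(C)(C)C
Why: DMAP-catalysed carbonate formation turns the MBH-type alcohol into the usual leaving group for Lewis-base catalysis.

Step 9
Reactants: 13 allylic tert-butyl carbonate (both C9 epimers); 14 isobutyric acid
Product: 16 methyl (2E,6Z)-6-methyl-2-[(1S,2S)-1-(2-methylpropanoyloxy)-2,3-bis(triethylsilyloxy)propyl]-8-(triethylsilyloxy)octa-2,6-dienoate, via allylic phosphonium isobutyrate 15 (not isolated)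
Conditions: 14 (3 equiv), N-[1-(diphenylphosphanyl)-3-methylbutan-2-yl]-3,5-bis(trifluoromethyl)benzamide (10 mol %; enantiomer chosen for the C9 configuration of 16), toluene, 0 °C to rt
Reagents that add atoms: none
Why: Proposed new method: the chiral nucleophilic phosphine adds at C1 and expels tert-butyl carbonate (SN2′), so both C9 epimers give the same allylic phosphonium 15; the carbonate collapses to CO2 and tert-butoxide, which deprotonates 14, and amide N–H-guided attack of isobutyrate at C9 with SN2′ loss of the phosphine re-forms the (E)-C1=C10 bond and sets C9 (S) under catalyst control, irreversibly because the carboxylate product is a far poorer leaving group than the carbonate; the closest known reaction type is the chiral Lewis-base-catalysed SN2′–SN2′ allylic substitution of MBH carbonates, not yet shown for β-alkyl-substituted carbonates, for a carboxylic acid nucleophile, or as a stereoconvergent correction of a carbinol epimer mixture.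

Step 10
Reactants: 16 allylic isobutyrate
Product: 17 methyl (2E,6Z)-6-methyl-2-[(1S,2R)-1-(2-methylpropanoyloxy)-3-oxo-2-(triethylsilyloxy)propyl]-8-oxoocta-2,6-dienoate
Conditions: (COCl)2 (5 equiv), DMSO (10 equiv), CH2Cl2, −78 to −30 °C; then Et3N, −78 to 0 °C
Reagents that add atoms: none
Why: Swern conditions cleave and oxidise primary triethylsilyl ethers directly, so both the C6 and C7 termini become aldehydes in one operation while the secondary C8 silyl ether survives.

Step 11
Reactants: 17 dialdehyde; 18 methyl propiolate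
Product: 20 methyl (2E,6Z)-2-[(1S,2S)-3-hydroxy-4-(methoxycarbonyl)-1-(2-methylpropanoyloxy)-2-(triethylsilyloxy)pent-4-en-1-yl]-6-methyl-8-oxoocta-2,6-dienoate (both C7 epimers), via vinylalane 19 (not isolated)
Conditions: 18 (1.1 equiv), iBu2AlH (1.05 equiv), N-methylmorpholine N-oxide, THF, 0 °C; then 17, −78 to −20 °C
Reagents that add atoms: none
Why: Vinylalumination (an MBH-type addition under non-basic conditions, avoiding β-elimination of the C9 ester) is chemoselective for the α-silyloxy aldehyde over the β,β-disubstituted enal; the new C7 carbinol is erased in step 12.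

Step 12
Reactants: 20 MBH-type alcohol (both C7 epimers)
Product: 21 methyl (2E,6Z)-2-[(1S,2S,3Z)-5-bromo-4-(methoxycarbonyl)-1-(2-methylpropanoyloxy)-2-(triethylsilyloxy)pent-3-en-1-yl]-6-methyl-8-oxoocta-2,6-dienoate
Conditions: N-bromosuccinimide, Me2S, CH2Cl2, 0 °C to rt
Reagents that add atoms: N-bromosuccinimide, O=C1CCC(=O)N1Br
Why: Corey–Kim-type SN2′ bromination of an MBH alcohol gives the (Z)-2-(bromomethyl)enoate; the enal, esters and secondary silyl ether are inert.

Step 13
Reactants: 21 allylic bromide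
Product: 24 methyl (1(10)E,4Z,6R,7R,8S,9S)-8-hydroxy-9-(2-methylpropanoyloxy)-12-oxo-6,12-epoxygermacra-1(10),4,11(13)-trien-14-oate, via hydroxy ester 22 (not isolated), via silyl lactone 23 (not isolated)
Conditions: CrCl2 (8 equiv), THF/DMF, 2 mM, rt; then 1 M HCl, THF, 0 °C
Reagents that add atoms: none
Why: Intramolecular Nozaki–Hiyama allylation (γ-attack of the allylchromium at the enal) forms C6–C7 and the ring; the anti mode gives the trans C6/C7 pair, and allylic strain (H8 in plane, aldehyde approaching anti to the C8–C9 bond) sets C7 relative to C8; the chromium alkoxide then lactonises onto C12 and the acid work-up removes the C8 silyl group.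

Step 14
Reactants: 25 S-tert-butyl acetothioacetate
Product: 26 S-tert-butyl 2-methyl-3-oxobutanethioate
Conditions: MeI (1.05 equiv), K2CO3, acetone, rt
Reagents that add atoms: iodomethane, CI
Why: Mono C-methylation of the β-keto thioester enolate.

Step 15
Reactants: 24 8-hydroxy germacranolide; 26 S-tert-butyl 2-methyl-3-oxobutanethioate
Product: 27 methyl (1(10)E,4Z,6R,7S,8S,9S)-8-(2-methyl-3-oxobutanoyloxy)-9-(2-methylpropanoyloxy)-12-oxo-6,12-epoxygermacra-1(10),4,11(13)-trien-14-oate (both C2′ epimers)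
Conditions: AgOCOCF3 (1.3 equiv), THF, rt, dark
Reagents that add atoms: none
Why: Silver-promoted thioester activation (acylketene-type transacylation) esterifies the hindered C8 alcohol at room temperature under non-basic conditions, so the C9 isobutyrate does not migrate.

Step 16
Reactants: 27 8-O-(2-methylacetoacetyl) germacranolide (both C2′ epimers)
Product: 28 CNP0280649.2 (target)
Conditions: TiCl2(TADDOLato)(MeCN)2 (10 mol %; TADDOL = (4R,5R)-2,2-dimethyl-α,α,α′,α′-tetra(1-naphthyl)-1,3-dioxolane-4,5-dimethanol), 3-(4-nitrophenyl)-2-(phenylsulfonyl)oxaziridine (1.2 equiv), CH2Cl2, rt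
Reagents that add atoms: 3-(4-nitrophenyl)-2-(phenylsulfonyl)oxaziridine, O=S(=O)(c1ccccc1)N1OC1c1ccc(cc1)[N+](=O)[O-]
Why: Titanium–TADDOLate-catalysed electrophilic α-hydroxylation of the β-keto ester; both C2′ epimers converge through the titanium enolate and the catalyst selects the face to give C2′ (S), with the enantiomeric complex available should the sense prove opposite.

## Compound list

1 | nerol, (2Z)-3,7-dimethylocta-2,6-dien-1-ol | CC(C)=CCC/C(C)=C\CO | starting material
2 | neryl triethylsilyl ether | CC(C)=CCC/C(C)=C\CO[Si](CC)(CC)CC | intermediate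
3 | ozonide, 3,3-dimethyl-5-[(3Z)-3-methyl-5-(triethylsilyloxy)pent-3-en-1-yl]-1,2,4-trioxolane | CC1(C)OOC(CC/C(C)=C\CO[Si](CC)(CC)CC)O1 | intermediate
4 | (4Z)-4-methyl-6-(triethylsilyloxy)hex-4-enal | O=CCC/C(C)=C\CO[Si](CC)(CC)CC | intermediate
5 | methyl (triphenylphosphoranylidene)acetate | COC(=O)C=P(c1ccccc1)(c1ccccc1)c1ccccc1 | starting material
6 | methyl bromo(triphenylphosphoranylidene)acetate | COC(=O)C(Br)=P(c1ccccc1)(c1ccccc1)c1ccccc1 | intermediate
7 | methyl (2Z,6Z)-2-bromo-6-methyl-8-(triethylsilyloxy)octa-2,6-dienoate | COC(=O)/C(Br)=C/CC/C(C)=C\CO[Si](CC)(CC)CC | intermediate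
8 | methyl (4S)-2,2-dimethyl-1,3-dioxolane-4-carboxylate | COC(=O)[C@@H]1COC(C)(C)O1 | starting material
9 | methyl (2S)-2,3-dihydroxypropanoate | COC(=O)[C@@H](O)CO | intermediate
10 | methyl (2S)-2,3-bis(triethylsilyloxy)propanoate | COC(=O)[C@@H](O[Si](CC)(CC)CC)CO[Si](CC)(CC)CC | intermediate
11 | (2S)-2,3-bis(triethylsilyloxy)propanal | O=C[C@@H](O[Si](CC)(CC)CC)CO[Si](CC)(CC)CC | intermediate
12 | methyl (2E,6Z)-2-[(2S)-1-hydroxy-2,3-bis(triethylsilyloxy)propyl]-6-methyl-8-(triethylsilyloxy)octa-2,6-dienoate, both C9 epimers | COC(=O)/C(=C/CC/C(C)=C\CO[Si](CC)(CC)CC)C(O)[C@@H](O[Si](CC)(CC)CC)CO[Si](CC)(CC)CC | intermediate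
13 | tert-butyl carbonate of 12, both C9 epimers | COC(=O)/C(=C/CC/C(C)=C\CO[Si](CC)(CC)CC)C(OC(=O)OC(C)(C)C)[C@@H](O[Si](CC)(CC)CC)CO[Si](CC)(CC)CC | intermediate
14 | isobutyric acid, 2-methylpropanoic acid | CC(C)C(=O)O | starting material
15 | allylic phosphonium isobutyrate (phosphorus on C1, C9=C10 alkene; C1 configuration and alkene geometry not assigned; catalyst stereochemistry not shown) | COC(=O)C(=C[C@@H](O[Si](CC)(CC)CC)CO[Si](CC)(CC)CC)C(CC/C(C)=C\CO[Si](CC)(CC)CC)[P+](c1ccccc1)(c1ccccc1)CC(NC(=O)c1cc(C(F)(F)F)cc(C(F)(F)F)c1)C(C)C.CC(C)C(=O)[O-] | intermediate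
16 | methyl (2E,6Z)-6-methyl-2-[(1S,2S)-1-(2-methylpropanoyloxy)-2,3-bis(triethylsilyloxy)propyl]-8-(triethylsilyloxy)octa-2,6-dienoate | COC(=O)/C(=C/CC/C(C)=C\CO[Si](CC)(CC)CC)[C@H](OC(=O)C(C)C)[C@@H](O[Si](CC)(CC)CC)CO[Si](CC)(CC)CC | intermediate
17 | methyl (2E,6Z)-6-methyl-2-[(1S,2R)-1-(2-methylpropanoyloxy)-3-oxo-2-(triethylsilyloxy)propyl]-8-oxoocta-2,6-dienoate | COC(=O)/C(=C/CC/C(C)=C\C=O)[C@H](OC(=O)C(C)C)[C@@H](O[Si](CC)(CC)CC)C=O | intermediate
18 | methyl propiolate | C#CC(=O)OC | starting material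
19 | [1-(methoxycarbonyl)ethenyl]bis(2-methylpropyl)aluminium | C=C(C(=O)OC)[Al](CC(C)C)CC(C)C | intermediate
20 | methyl (2E,6Z)-2-[(1S,2S)-3-hydroxy-4-(methoxycarbonyl)-1-(2-methylpropanoyloxy)-2-(triethylsilyloxy)pent-4-en-1-yl]-6-methyl-8-oxoocta-2,6-dienoate, both C7 epimers | COC(=O)/C(=C/CC/C(C)=C\C=O)[C@H](OC(=O)C(C)C)[C@@H](O[Si](CC)(CC)CC)C(O)C(=C)C(=O)OC | intermediate
21 | methyl (2E,6Z)-2-[(1S,2S,3Z)-5-bromo-4-(methoxycarbonyl)-1-(2-methylpropanoyloxy)-2-(triethylsilyloxy)pent-3-en-1-yl]-6-methyl-8-oxoocta-2,6-dienoate | COC(=O)/C(=C/CC/C(C)=C\C=O)[C@H](OC(=O)C(C)C)[C@@H](O[Si](CC)(CC)CC)/C=C(\CBr)C(=O)OC | intermediate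
22 | dimethyl (1(10)E,4Z,6R,7S,8S,9S)-6-hydroxy-9-(2-methylpropanoyloxy)-8-(triethylsilyloxy)germacra-1(10),4,11(13)-triene-12,14-dioate (formed as its chromium alkoxide) | O[C@@H]1/C=C(/C)CC/C=C(/C(=O)OC)[C@H](OC(=O)C(C)C)[C@@H](O[Si](CC)(CC)CC)[C@H]1C(=C)C(=O)OC | intermediate
23 | methyl (1(10)E,4Z,6R,7S,8S,9S)-9-(2-methylpropanoyloxy)-12-oxo-8-(triethylsilyloxy)-6,12-epoxygermacra-1(10),4,11(13)-trien-14-oate | C=C1C(=O)O[C@@H]2/C=C(/C)CC/C=C(/C(=O)OC)[C@H](OC(=O)C(C)C)[C@@H](O[Si](CC)(CC)CC)[C@@H]12 | intermediate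
24 | methyl (1(10)E,4Z,6R,7R,8S,9S)-8-hydroxy-9-(2-methylpropanoyloxy)-12-oxo-6,12-epoxygermacra-1(10),4,11(13)-trien-14-oate | C=C1C(=O)O[C@@H]2/C=C(/C)CC/C=C(/C(=O)OC)[C@H](OC(=O)C(C)C)[C@@H](O)[C@@H]12 | intermediate
25 | S-tert-butyl acetothioacetate, S-tert-butyl 3-oxobutanethioate | CC(=O)CC(=O)SC(C)(C)C | starting material
26 | S-tert-butyl 2-methyl-3-oxobutanethioate | CC(=O)C(C)C(=O)SC(C)(C)C | intermediate
27 | methyl (1(10)E,4Z,6R,7S,8S,9S)-8-(2-methyl-3-oxobutanoyloxy)-9-(2-methylpropanoyloxy)-12-oxo-6,12-epoxygermacra-1(10),4,11(13)-trien-14-oate, both C2′ epimers | C=C1C(=O)O[C@@H]2/C=C(/C)CC/C=C(/C(=O)OC)[C@H](OC(=O)C(C)C)[C@@H](OC(=O)C(C)C(C)=O)[C@@H]12 | intermediate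
28 | CNP0280649.2, (6R,7S,8S,9S)-8-[(2S)-2-hydroxy-2-methyl-3-oxobutanoyloxy]-9-(2-methylpropanoyloxy) 6,12-olide 14-methyl ester | C=C1C(=O)O[C@@H]2/C=C(/C)CC/C=C(/C(=O)OC)[C@H](OC(=O)C(C)C)[C@@H](OC(=O)[C@@](C)(O)C(C)=O)[C@@H]12 | target

## Step count and risks

Total: 16 steps. Longest linear sequence: 12 steps (steps 4–13, 15, 16; the nerol branch, steps 1–3 then 7–13, 15, 16, is equally long).

The three steps most likely to fail:

Step 9 (the proposed new acyloxylation). Phosphine addition at the alkyl-bearing C1 may be slow, tert-butoxide may cause elimination to a diene before it is buffered, and the catalyst may be mismatched with the C8 centre. The fallback uses known chemistry, sets out from 12 and comes back at 16. Alcohol 12 is oxidised with Dess–Martin periodinane to the enone methyl (2E,6Z)-6-methyl-2-[(2S)-2,3-bis(triethylsilyloxy)propanoyl]-8-(triethylsilyloxy)octa-2,6-dienoate F4. Felkin–Anh-controlled 1,2-reduction (NaBH4, CeCl3, MeOH, −78 °C, or an oxazaborolidine with catecholborane) gives the 8,9-syn alcohol methyl (2E,6Z)-2-[(1S,2S)-1-hydroxy-2,3-bis(triethylsilyloxy)propyl]-6-methyl-8-(triethylsilyloxy)octa-2,6-dienoate F5. Acylation with isobutyryl chloride, pyridine and DMAP gives 16.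

Step 13 (ring closure). Risks are medium-ring strain and oligomerisation, 1,4-loss of the C8 silyloxy group from the allylchromium, and the C6/C7 facial selectivity, which rests on a model. The fallback changes how the allyl nucleophile is made, sets out from 20 and comes back at 24. Alcohol 20 is acetylated (Ac2O, DMAP) to the MBH acetate methyl (2E,6Z)-2-[(1S,2S)-3-acetoxy-4-(methoxycarbonyl)-1-(2-methylpropanoyloxy)-2-(triethylsilyloxy)pent-4-en-1-yl]-6-methyl-8-oxoocta-2,6-dienoate F6. Zerovalent palladium (Pd(PPh3)4) ionises it to a π-allyl complex, InI turns this into an allylindium, and this cyclises onto the enal at high dilution through a different transition state; the same acid work-up gives 24.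

Step 7 (Nozaki–Hiyama–Kishi coupling of an α-bromoenoate). The α-chromio enoate may equilibrate through an allenoate and lose geometry, or couple sluggishly; an E/Z mixture at C1=C10 would be tolerable because step 9 re-forms that alkene. The fallback sets out from 4 (with 5 and 11) and comes back at 12. Aldehyde 4 is olefinated with ylide 5 without bromination to the enoate methyl (2E,6Z)-6-methyl-8-(triethylsilyloxy)octa-2,6-dienoate F1. Me2AlSPh-mediated thia-Michael addition and aldol trapping with 11 give methyl 2-[(2S)-1-hydroxy-2,3-bis(triethylsilyloxy)propyl]-6-methyl-3-(phenylsulfanyl)-8-(triethylsilyloxy)oct-6-enoate F2. Oxidation (NaIO4) gives the sulfoxide methyl 2-[(2S)-1-hydroxy-2,3-bis(triethylsilyloxy)propyl]-6-methyl-3-(phenylsulfinyl)-8-(triethylsilyloxy)oct-6-enoate F3, and thermal syn-elimination returns 12.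

## Further compounds

F1 | step 7 | methyl (2E,6Z)-6-methyl-8-(triethylsilyloxy)octa-2,6-dienoate | COC(=O)/C=C/CC/C(C)=C\CO[Si](CC)(CC)CC
F2 | step 7 | methyl 2-[(2S)-1-hydroxy-2,3-bis(triethylsilyloxy)propyl]-6-methyl-3-(phenylsulfanyl)-8-(triethylsilyloxy)oct-6-enoate | COC(=O)C(C(CC/C(C)=C\CO[Si](CC)(CC)CC)Sc1ccccc1)C(O)[C@@H](O[Si](CC)(CC)CC)CO[Si](CC)(CC)CC
F3 | step 7 | methyl 2-[(2S)-1-hydroxy-2,3-bis(triethylsilyloxy)propyl]-6-methyl-3-(phenylsulfinyl)-8-(triethylsilyloxy)oct-6-enoate | COC(=O)C(C(CC/C(C)=C\CO[Si](CC)(CC)CC)S(=O)c1ccccc1)C(O)[C@@H](O[Si](CC)(CC)CC)CO[Si](CC)(CC)CC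
F4 | step 9 | methyl (2E,6Z)-6-methyl-2-[(2S)-2,3-bis(triethylsilyloxy)propanoyl]-8-(triethylsilyloxy)octa-2,6-dienoate | COC(=O)/C(=C/CC/C(C)=C\CO[Si](CC)(CC)CC)C(=O)[C@@H](O[Si](CC)(CC)CC)CO[Si](CC)(CC)CC
F5 | step 9 | methyl (2E,6Z)-2-[(1S,2S)-1-hydroxy-2,3-bis(triethylsilyloxy)propyl]-6-methyl-8-(triethylsilyloxy)octa-2,6-dienoate | COC(=O)/C(=C/CC/C(C)=C\CO[Si](CC)(CC)CC)[C@H](O)[C@@H](O[Si](CC)(CC)CC)CO[Si](CC)(CC)CC
F6 | step 13 | methyl (2E,6Z)-2-[(1S,2S)-3-acetoxy-4-(methoxycarbonyl)-1-(2-methylpropanoyloxy)-2-(triethylsilyloxy)pent-4-en-1-yl]-6-methyl-8-oxoocta-2,6-dienoate | COC(=O)/C(=C/CC/C(C)=C\C=O)[C@H](OC(=O)C(C)C)[C@@H](O[Si](CC)(CC)CC)C(OC(C)=O)C(=C)C(=O)OC
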